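## Retrosynthetic overview
1. 14 ⇒ 13: the last step is hydrogenolysis of the benzyl ester that masks the B-ring CO2H.
2. 13 ⇒ 6 + 11: the depside link is cut at the aryl C3–O bond, not at the hindered acyl C–O bond. This is the new step, a Rh(II) quinoid-carbene O–H insertion.
3. 11 ⇒ 10 ⇒ 9 ⇒ 7: iodine(III) is placed on C3 of benzyl divarate, the ester comes from the acid, and the acid comes from 5-propylresorcinol by carboxylation.
4. 6 ⇒ 5 ⇒ 3 ⇒ 1: Pinnick oxidation, Vilsmeier–Haack formylation and O-methylation of olivetol.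
5. No ring is formed. Both benzene rings are bought intact in 1 and 7.

Assumption: the SMILES holds no stereocentre and no stereo-defined double bond, so the target is achiral and "single enantiomer" calls for no stereocontrol.

## Route

Step 1
Reactants: 1 olivetol (5-pentylbenzene-1,3-diol)
Product: 3 1,3-dimethoxy-5-pentylbenzene, via 3-methoxy-5-pentylphenol 2 (not isolated)
Conditions: MeI (2.5 equiv), K2CO3, acetone, reflux
Reagents that add atoms: iodomethane CI
Why: Williamson ether synthesis, in which both phenoxides are O-alkylated one after the other by MeI and C-alkylation is negligible in acetone.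

Step 2
Reactants: 3 1,3-dimethoxy-5-pentylbenzene
Product: 5 2,4-dimethoxy-6-pentylbenzaldehyde, via aryl iminium dichlorophosphate 4 (not isolated)
Conditions: POCl3, DMF, 0 → 80 °C; then ice-water
Reagents that add atoms: N,N-dimethylformamide CN(C)C=O; water O
Why: Vilsmeier–Haack formylation, in which the chloroiminium ion attacks para to one OMe and ortho to the other (the carbon next to the pentyl chain) rather than the carbon between the two OMe groups, and water hydrolyses 4 to the aldehyde.

Step 3
Reactants: 5 2,4-dimethoxy-6-pentylbenzaldehyde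
Product: 6 2,4-dimethoxy-6-pentylbenzoic acid
Conditions: NaClO2, NaH2PO4, 2-methylbut-2-ene (excess), t-BuOH/H2O, rt
Reagents that add atoms: sodium chlorite [Na+].[O-]Cl=O
Why: Pinnick oxidation, in which chlorous acid adds to the aldehyde and fragments to the acid while the alkene traps HOCl so that the electron-rich ring is not chlorinated.

Step 4
Reactants: 7 5-propylbenzene-1,3-diol (divarinol)
Product: 9 2,4-dihydroxy-6-propylbenzoic acid, via magnesium salicylate chelate 8 (not isolated)
Conditions: MeOMgOCO2Me (2 M in DMF), 120 °C; then aq. HCl, 0 °C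
Reagents that add atoms: methyl magnesium carbonate COC(=O)[O-].C[O-].[Mg+2]
Why: Kolbe–Schmitt-type carboxylation with Stiles' reagent, in which Mg binds the phenoxide, CO2 is delivered to the ortho carbon next to the alkyl chain as with other 5-alkylresorcinols, and chelate 8 is the thermodynamic sink until cold acid frees 9.

Step 5
Reactants: 9 2,4-dihydroxy-6-propylbenzoic acid
Product: 10 benzyl 2,4-dihydroxy-6-propylbenzoate
Conditions: BnBr (1.0 equiv), KHCO3, DMF, rt
Reagents that add atoms: benzyl bromide BrCc1ccccc1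
Why: SN2 O-alkylation of the carboxylate, since KHCO3 deprotonates only the CO2H and not the phenols, and room temperature avoids decarboxylation.

Step 6
Reactants: 10 benzyl 2,4-dihydroxy-6-propylbenzoate
Product: 11 benzyl 2-hydroxy-4-oxido-3-(phenyliodonio)-6-propylbenzoate (C3 iodonium zwitterion)
Conditions: PhI(OAc)2 (1.05 equiv), KOH (2 equiv), MeOH, 0 °C
Reagents that add atoms: (diacetoxyiodo)benzene CC(=O)OI(OC(C)=O)c1ccccc1
Why: Iodonium ylide (zwitterion) formation as known for 1,3-dicarbonyl compounds and acylresorcinols, in which the phenoxide attacks I(III) through C3 (the carbon flanked by both oxygens), C5 is shielded by the propyl group, and the hindered phenoxide-deactivated benzyl ester survives cold methanolic base.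

Step 7
Reactants: 11 benzyl 2-hydroxy-4-oxido-3-(phenyliodonio)-6-propylbenzoate; 6 2,4-dimethoxy-6-pentylbenzoic acid (1.5 equiv)
Product: 13 benzyl 3-[(2,4-dimethoxy-6-pentylbenzoyl)oxy]-2,4-dihydroxy-6-propylbenzoate, via rhodium quinoid carbene 12 (not isolated)
Conditions: Rh2(esp)2 (2 mol %), 4 Å MS, CH2Cl2, 0 °C → rt, 11 added in portions
Reagents that add atoms: none
Why: Proposed new method: Rh(II)-catalysed formal O–H insertion of a benzoic acid into a quinoid carbene released from a resorcylate iodonium zwitterion, which makes the depside link at the aryl C3–O bond; the ylidic C3 of 11 binds an axial site of Rh2(esp)2 and expels PhI to give the electrophilic carbene 12, the carboxyl oxygen of 6 adds to C3, and proton transfer with re-aromatisation frees 13 and the catalyst, so the site is fixed by where iodine sat, no phenyl ester can form because PhI is the leaving group, the two ortho groups of 6 do not interfere because its remote oxygen is the nucleophile, and the chelating esp ligands resist exchange with 6; the closest known reaction type is the Rh(II)-catalysed O–H insertion of carboxylic acids into carbenes from diazo compounds, quinone diazides or 1,3-dicarbonyl iodonium ylides.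

Step 8
Reactants: 13 benzyl 3-[(2,4-dimethoxy-6-pentylbenzoyl)oxy]-2,4-dihydroxy-6-propylbenzoate
Product: 14 3-[(2,4-dimethoxy-6-pentylbenzoyl)oxy]-2,4-dihydroxy-6-propylbenzoic acid (target)
Conditions: H2 (1 atm), 10 % Pd/C, EtOAc, rt
Reagents that add atoms: none
Why: Catalytic hydrogenolysis of the benzyl ester, in which the aryl ester, methyl ethers and phenols are inert and the neutral room-temperature conditions avoid acyl migration and decarboxylation.

## Compound list
1 | olivetol (5-pentylbenzene-1,3-diol) | CCCCCc1cc(O)cc(O)c1 | starting material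
2 | 3-methoxy-5-pentylphenol | CCCCCc1cc(O)cc(OC)c1 | intermediate
3 | 1,3-dimethoxy-5-pentylbenzene | CCCCCc1cc(OC)cc(OC)c1 | intermediate
4 | [(2,4-dimethoxy-6-pentylphenyl)methylidene]dimethylammonium dichlorophosphate | CCCCCc1cc(OC)cc(OC)c1C=[N+](C)C.[O-]P(=O)(Cl)Cl | intermediate
5 | 2,4-dimethoxy-6-pentylbenzaldehyde | CCCCCc1cc(OC)cc(OC)c1C=O | intermediate
6 | 2,4-dimethoxy-6-pentylbenzoic acid | CCCCCc1cc(OC)cc(OC)c1C(=O)O | intermediate
7 | 5-propylbenzene-1,3-diol (divarinol) | CCCc1cc(O)cc(O)c1 | starting material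
8 | magnesium 4-hydroxy-2-oxido-6-propylbenzoate (chelate) | CCCc1cc(O)cc([O-])c1C(=O)[O-].[Mg+2] | intermediate
9 | 2,4-dihydroxy-6-propylbenzoic acid | CCCc1cc(O)cc(O)c1C(=O)O | intermediate
10 | benzyl 2,4-dihydroxy-6-propylbenzoate | CCCc1cc(O)cc(O)c1C(=O)OCc1ccccc1 | intermediate
11 | benzyl 2-hydroxy-4-oxido-3-(phenyliodonio)-6-propylbenzoate | CCCc1cc([O-])c([I+]c2ccccc2)c(O)c1C(=O)OCc1ccccc1 | intermediate
12 | Rh2(esp)2 quinoid carbene (C3 carbene carbon, C4 ketone, C2 enol OH, C1 CO2Bn, C6 propyl) | CCCC1=CC(=O)C(=[Rh+2][Rh+2])C(O)=C1C(=O)OCc1ccccc1.CC(C)(Cc1cccc(CC(C)(C)C(=O)[O-])c1)C(=O)[O-].CC(C)(Cc1cccc(CC(C)(C)C(=O)[O-])c1)C(=O)[O-] | intermediate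
13 | benzyl 3-[(2,4-dimethoxy-6-pentylbenzoyl)oxy]-2,4-dihydroxy-6-propylbenzoate | CCCCCc1cc(OC)cc(OC)c1C(=O)Oc1c(O)cc(CCC)c(C(=O)OCc2ccccc2)c1O | intermediate
14 | 3-[(2,4-dimethoxy-6-pentylbenzoyl)oxy]-2,4-dihydroxy-6-propylbenzoic acid | CCCCCc1cc(OC)cc(OC)c1C(=O)Oc1c(O)cc(CCC)c(C(=O)O)c1O | target

## Summary
Total step count: 8 (steps 1–3 for the A-ring acid, steps 4–6 for the B-ring zwitterion, steps 7–8 after convergence).
Longest linear sequence: 5 steps (1 → 3 → 5 → 6 → 13 → 14, and equally 7 → 9 → 10 → 11 → 13 → 14).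

## Steps most likely to fail

**Step 7 (proposed new step).**
- Risks:
  - 1,4-phenyl shift from I to O in 11.
  - Arylation of the electron-rich ring of 6 by the carbene.
  - Insertion into phenolic O–H or adventitious water.
  - Protonation of 11 by 6, which slows carbene formation.
- Fallback (known chemistry, acyl C–O bond formation on a protected 3-phenol): it sets out from 10, uses 6, and comes back at 14. Rieche formylation of 10 (Cl2CHOMe, TiCl4, CH2Cl2, 0 °C) gives benzyl 3-formyl-2,4-dihydroxy-6-propylbenzoate F1. BnBr and K2CO3 in DMF give benzyl 2,4-bis(benzyloxy)-3-formyl-6-propylbenzoate F2. Baeyer–Villiger oxidation with mCPBA in CH2Cl2 gives the aryl formate benzyl 2,4-bis(benzyloxy)-3-(formyloxy)-6-propylbenzoate F3, which K2CO3 in MeOH cleaves to benzyl 2,4-bis(benzyloxy)-3-hydroxy-6-propylbenzoate F4. Acid 6 is activated with (CF3CO)2O in toluene as 2,4-dimethoxy-6-pentylbenzoic trifluoroacetic anhydride F5. This acylates F4 to benzyl 2,4-bis(benzyloxy)-3-[(2,4-dimethoxy-6-pentylbenzoyl)oxy]-6-propylbenzoate F6. H2 over Pd/C in EtOAc then removes all three benzyl groups and gives 14.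

**Step 6.**
- Risks:
  - Attack of I(III) at C5.
  - Oxidation of the resorcinol ring to quinoid products.
  - A zwitterion too labile to isolate.
- Fallback (peroxide chemistry in place of iodine(III), skipping steps 6 and 7): it sets out from 6 and 10 and comes back at 13. Acid 6 is converted with DCC and H2O2 (CH2Cl2/Et2O, 0 °C) into bis(2,4-dimethoxy-6-pentylbenzoyl) peroxide F7. This is warmed with 10 in CHCl3, the old ortho-acyloxylation of phenols by diaroyl peroxides. The free 4-OH attacks the O–O bond, because both carbonyl groups are blocked by their ortho substituents. The product is benzyl 4-[(2,4-dimethoxy-6-pentylbenzoyl)peroxy]-2-hydroxy-6-propylbenzoate F8. Its [3,3] shift should go to C3, since the same 2-OH···O=C chelate bond fixation sends Claisen rearrangements of 4-allyloxy-2-hydroxyaryl carbonyl compounds to C3, and C5 is hindered by the propyl group. Tautomerisation then gives 13, and the other half of F7 is recovered as 6.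

**Step 4.**
- Risks:
  - Incomplete conversion.
  - The 2,6-dihydroxy-4-propyl regioisomer.
  - Decarboxylation of 9 on work-up.
- Fallback (C1 unit brought in as an aldehyde and then oxidised): it sets out from 7 and comes back at 9. Vilsmeier–Haack formylation of 7 (POCl3, DMF, 0 °C → rt) gives [(2,4-dihydroxy-6-propylphenyl)methylidene]dimethylammonium dichlorophosphate F9. Hydrolysis in ice-water gives 2,4-dihydroxy-6-propylbenzaldehyde F10. Chlorite oxidation (NaClO2, NaH2PO4, DMSO/H2O, rt) then gives 9.

## Further compounds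
F1 | step 7 | benzyl 3-formyl-2,4-dihydroxy-6-propylbenzoate | CCCc1cc(O)c(C=O)c(O)c1C(=O)OCc1ccccc1
F2 | step 7 | benzyl 2,4-bis(benzyloxy)-3-formyl-6-propylbenzoate | CCCc1cc(OCc2ccccc2)c(C=O)c(OCc2ccccc2)c1C(=O)OCc1ccccc1
F3 | step 7 | benzyl 2,4-bis(benzyloxy)-3-(formyloxy)-6-propylbenzoate | CCCc1cc(OCc2ccccc2)c(OC=O)c(OCc2ccccc2)c1C(=O)OCc1ccccc1
F4 | step 7 | benzyl 2,4-bis(benzyloxy)-3-hydroxy-6-propylbenzoate | CCCc1cc(OCc2ccccc2)c(O)c(OCc2ccccc2)c1C(=O)OCc1ccccc1
F5 | step 7 | 2,4-dimethoxy-6-pentylbenzoic trifluoroacetic anhydride | CCCCCc1cc(OC)cc(OC)c1C(=O)OC(=O)C(F)(F)F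
F6 | step 7 | benzyl 2,4-bis(benzyloxy)-3-[(2,4-dimethoxy-6-pentylbenzoyl)oxy]-6-propylbenzoate | CCCCCc1cc(OC)cc(OC)c1C(=O)Oc1c(OCc2ccccc2)cc(CCC)c(C(=O)OCc2ccccc2)c1OCc1ccccc1
F7 | step 6 | bis(2,4-dimethoxy-6-pentylbenzoyl) peroxide | CCCCCc1cc(OC)cc(OC)c1C(=O)OOC(=O)c1c(CCCCC)cc(OC)cc1OC
F8 | step 6 | benzyl 4-[(2,4-dimethoxy-6-pentylbenzoyl)peroxy]-2-hydroxy-6-propylbenzoate | CCCCCc1cc(OC)cc(OC)c1C(=O)OOc1cc(O)c(C(=O)OCc2ccccc2)c(CCC)c1
F9 | step 4 | [(2,4-dihydroxy-6-propylphenyl)methylidene]dimethylammonium dichlorophosphate | CCCc1cc(O)cc(O)c1C=[N+](C)C.[O-]P(=O)(Cl)Cl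
F10 | step 4 | 2,4-dihydroxy-6-propylbenzaldehyde | CCCc1cc(O)cc(O)c1C=O
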